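The rate constants are invented.

Each closed, stirred vessel here starts from the same L and differs from its fellows in the D poured in.

    L + D ⇌ Z + J (K1 = 0.95, k1 = 0.070 M⁻¹ s⁻¹)
    J + D ⇌ Z + G (K2 = 0.16, k2 = 0.58 M⁻¹ s⁻¹)
    G + D ⇌ Z + Q (K3 = 3.4, k3 = 0.073 M⁻¹ s⁻¹)
    Z → E (k4 = 0.0073 s⁻¹)
    D ⇌ X (K5 = 1.4, k5 = 0.0022 s⁻¹)

| setting | Sunday's | Wednesday's | Tuesday's |
|---|---|---|---|
| L | 49 mM | 49 mM | 49 mM |
| D | 2.00 equiv | 8.00 equiv | 4.00 equiv |
| time | 25 min | 25 min | 25 min |

- which of these there is most of at the end, counted by the L in it, Sunday's (G / L / J / Q)
- which of these there is most of at the end, counted by the L in it, Wednesday's (G / L / J / Q)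
- which of these there is most of at the end, counted by the L in it, Tuesday's (G / L / J / Q)
- the largest of these amounts at the end, in percent of the L charged, Sunday's
- the largest of these amounts at the end, in percent of the L charged, Wednesday's
- the largest of these amounts at the end, in percent of the L charged, Tuesday's

*What does an L cost in D?* Each exchange takes one D and frees one Z, so an L needs 3 D to become Q.

*So what do you count first?* Sunday's has 0.667, Tuesday's 1.33 and Wednesday's 2.67 of what I call the cover: the equivalents of D charged per L, divided by the 3 exchanges that turn L into Q.

*And a cover below one?* Then D is the limiting reagent. Sunday's cover is below one, so Sunday's flask can pay for a mean of 2.00 exchanges per L at most, and Q can reach 66.7% of the L at most.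

*But X takes D away, doesn't it?* For a time. D and X turn into each other, and once they balance, a share of 41.7% of the unspent D stands free. X can turn back, so I keep it in the cover.

*And Z, can't it undo the exchanges?* It can. Z leaves for E with a half-life of 1.58 min, but while it stands it can fall back, so I don't count the exchanges as one-way.

*Does the cover tell you how far a flask gets by the end?* No, it is a ceiling on what the charge pays for, not a clock. I commit to Q first on Tuesday's and Wednesday's and to G or J first on Sunday's, and I give no percentages.

The forecast goes further and names J for Sunday's, where I left G open. It gives J at 35% on Sunday's, Q at 78% on Tuesday's and Q at 98.5% on Wednesday's. Its grounds for Sunday's are these: “At 2 equiv D runs short and the mixture stalls spread over J, G and Q with J slightly ahead”.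

The simulation gives J at 33.0% on Sunday's, Q at 71.7% on Tuesday's and Q at 99.8% on Wednesday's, so the forecast's Tuesday's figure stands 6.3 percentage points high.

On Wednesday's, the last exchange has a relaxation half-life of 1.36 min at the end, shorter than the 25 min of the run. Sunday's stands at a mean of 1.50 exchanges per L at the end, below its ceiling, and at 250 min it reads 2.00, with D down to 0.0176% of its charge.

Wednesday's flask read at 6.0 min keeps its cover of 2.67, above one, so the charge can pay for 3 exchanges per L and any shortfall there belongs to the clock. That flask holds Q at 74.2%, a mean of 2.56 exchanges per L, with 36.3% of its D still free.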